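**Retrosynthetic overview**

1. Feature: the central rings B and C are hexasubstituted benzenes in which three O-bearing carbons alternate with three C-bearing carbons (outer CH2, central CH2, propionyl C=O), which is the pattern a vinylketene plus ynol ether benzannulation delivers.
2. Last disconnection: the two outer CH2–C bonds to the enolized triketone rings A and D (ortho-quinone methide from an ArCH2OBn handle, captured by preformed propionylfilicinic acid 21).
3. The propionyl groups of rings B and C go back to the single ring C–H (bromination, then a bromine–lithium-triggered O→C acyl shift from the neighbouring phenol ester).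
4. Key disconnection: in each of rings B and C the bonds C(outer CH2)–C(OH) and C(central CH2)–C(OSi) are cut, giving the methylene-linked bis-cyclobutenone 6 (central CH2 already on C2 of both four-membered rings) and two siloxyalkynes 10.
5. Ring order: cyclobutenones (bought) → rings B and C together (step 4) → rings A and D attached (step 9); 6 comes from 3-ethoxycyclobutenone, formaldehyde and benzyl alcohol, 10 from benzyl propargyl ether.

Key step: step 4

Remark: the target has no stereocentre; the enol forms drawn for rings A and D are one of several equivalent tautomers, and the intermediates of the twofold steps are written as if both halves had reacted.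

Remark: the cyclobutenone oxygen is carried as a benzyl ether, removed by hydrogenolysis at the end, because a simple alkyl aryl ether would need BBr3 or AlCl3, which the ArCH2OBn handle and the diarylmethane links would not survive; for the same reason the acyl group is placed by an anionic and not a Lewis acid Fries shift.

**Route**

Step 1
Reactants: 1 3-ethoxycyclobut-2-en-1-one (2 equiv); 2 formaldehyde
Product: 5 2,2'-methylenebis(3-hydroxycyclobut-2-en-1-one), via cyclobutane-1,3-dione 3 (not isolated), via 2-methylenecyclobutane-1,3-dione 4 (not isolated)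
Conditions: 0.1 M aq. HCl, 0 °C → rt; then 2 (37% aq., 0.5 equiv), rt
Reagents that add atoms: water, O
Why: Acid hydrolysis of the vinylogous ester frees the strongly enolized dione 3, which is trapped in the same flask by formaldehyde through Knoevenagel condensation to 4 and Michael addition of a second enol, the standard route from cyclic 1,3-diones to methylenebis(diones).

Step 2
Reactants: 5 2,2'-methylenebis(3-hydroxycyclobut-2-en-1-one)
Product: 6 2,2'-methylenebis[3-(benzyloxy)cyclobut-2-en-1-one]
Conditions: BnOH, PPh3, DIAD, THF, 0 °C → rt
Reagents that add atoms: benzyl alcohol, OCc1ccccc1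
Why: The bis-enol is a vinylogous carboxylic acid and so a good Mitsunobu pronucleophile, and the alkoxyphosphonium ion alkylates the ambident anion at oxygen, so each symmetric dione ring should give the single possible 3-benzyloxy enone (Mitsunobu O-alkylation).

Step 3
Reactants: 7 benzyl propargyl ether
Product: 10 3-benzyloxy-1-(triisopropylsiloxy)propyne, via lithium acetylide 8 (not isolated), via lithium ynolate 9 (not isolated)
Conditions: n-BuLi, THF, −78 °C; LiOOt-Bu (from t-BuOOH and LiN(SiMe3)2), −78 → 0 °C; TIPSOTf, −78 → 0 °C
Reagents that add atoms: tert-butyl hydroperoxide, CC(C)(C)OO; triisopropylsilyl triflate, CC(C)[Si](OS(=O)(=O)C(F)(F)F)(C(C)C)C(C)C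
Why: The acetylide attacks the electrophilic oxygen of the lithium peroxide to give the ynolate (acetylide oxidation), and the bulky, hard silyl triflate traps it at oxygen and not at carbon, which is the established one-flask entry to triisopropylsiloxyalkynes.

Step 4
Reactants: 6 2,2'-methylenebis[3-(benzyloxy)cyclobut-2-en-1-one]; 10 3-benzyloxy-1-(triisopropylsiloxy)propyne (2.5 equiv)
Product: 15 4,4'-methylenebis{5-(benzyloxy)-2-[(benzyloxy)methyl]-3-[(triisopropylsilyl)oxy]phenol}, via bis(vinylketene) 11 (not isolated), via bis(4-vinylcyclobutenone) 12 (not isolated), via bis(dienylketene) 13 (not isolated), via bis(cyclohexa-2,4-dienone) 14 (not isolated)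
Conditions: PhMe (0.1 M), 80 → 110 °C, sealed tube, argon
Reagents that add atoms: none
Why: Heating opens each cyclobutenone of 6 by four-electron conrotatory cleavage of its C1–C4 bond to the (1-benzyloxyvinyl)ketene 11, which the electron-rich siloxyalkyne intercepts in a [2+2] cycloaddition at the ketene C=C bond to give 4-vinylcyclobutenone 12. A second four-electron ring opening gives dienylketene 13, and each of rings B and C is then closed by thermal six-electron disrotatory electrocyclization, the ketene carbon bonding to the terminal CH2 of the alkoxyvinyl group, to dienone 14, which enolizes to the phenol. This is the Danheiser benzannulation of a cyclobutenone with a siloxyalkyne, run twice on one molecule and with a 3-alkoxycyclobutenone so that the arene emerges as a phloroglucinol with its three oxygens as OH, OTIPS and OBn. No stereocentre is formed, since the quaternary carbon of 12 is transient and is lost in the second ring opening. The step needs the alkyne carbon bearing CH2OBn to bond to the ketene carbonyl carbon and the siloxy-bearing carbon to bond to the old C2; the polarization of the ynol ether (nucleophilic carbon remote from oxygen) against the electrophilic ketene carbon secures this and places OTIPS meta to the new OH and next to the central CH2. The alkyne is used in excess and the temperature is capped at 110 °C so that each vinylketene is captured before it dimerizes or acylates product phenol, and so that the ArCH2OBn handle does not eliminate thermally.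

Step 5
Reactants: 15 4,4'-methylenebis{5-(benzyloxy)-2-[(benzyloxy)methyl]-3-[(triisopropylsilyl)oxy]phenol}
Product: 16 dipropanoate of 15 (both phenolic OH groups esterified)
Conditions: EtCOCl, Et3N, DMAP (cat.), CH2Cl2, 0 °C → rt
Reagents that add atoms: propionyl chloride, CCC(=O)Cl
Why: DMAP-catalysed O-acylation of the only free hydroxyl of each ring places the propionyl group next to the ring C–H it is to migrate to and protects the phenol against oxidation in the next step.

Step 6
Reactants: 16 dipropanoate of 15
Product: 17 dibromide of 16 (Br on the ring carbon between OBn and the propanoyloxy group of each ring)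
Conditions: NBS (2.05 equiv), MeCN, 0 °C → rt, dark
Reagents that add atoms: N-bromosuccinimide, O=C1CCC(=O)N1Br
Why: Electrophilic aromatic bromination should go to the only unsubstituted ring carbon, which is activated by the ortho benzyloxy and para siloxy groups, while the polar solvent and darkness keep the reaction ionic and spare the benzylic CH2 groups.

Step 7
Reactants: 17 dibromide of 16
Product: 19 1,1'-(methylenebis{6-(benzyloxy)-3-[(benzyloxy)methyl]-2-hydroxy-4-[(triisopropylsilyl)oxy]-5,1-phenylene})di(propan-1-one), via bis(aryllithium) 18 (not isolated)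
Conditions: n-BuLi (2.2 equiv), THF, −100 → −40 °C; aq. NH4Cl
Reagents that add atoms: none
Why: Bromine–lithium exchange is faster than attack of n-BuLi on the doubly ortho-substituted ester and gives an aryllithium next to the acyloxy group, which takes the propionyl group by 1,3 O→C migration (anionic ortho-Fries rearrangement) to the chelated lithium 2-acylphenoxide, with no Lewis acid that would ionize the ArCH2OBn handle.

Step 8
Reactants: 20 flopropione, 1-(2,4,6-trihydroxyphenyl)propan-1-one
Product: 21 propionylfilicinic acid, 3,5-dihydroxy-6,6-dimethyl-2-propanoylcyclohexa-2,4-dien-1-one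
Conditions: NaOMe, MeI (2.2 equiv), MeOH, 0 °C → rt
Reagents that add atoms: iodomethane, CI
Why: Twofold C-methylation of the phloroglucinol anion at one ring CH (alkylative dearomatization) is the classical access to acylfilicinic acids, and the gem-dimethyl compound should be separable from under- and over-methylated material.

Step 9
Reactants: 19 bis(hydroxy ketone) from step 7; 21 propionylfilicinic acid (3 equiv)
Product: 23 tetramer with rings B and C still protected (OBn on the carbon between central CH2 and propionyl, OTIPS on the carbon between the two CH2 groups), via bis(ortho-quinone methide) 22 (not isolated)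
Conditions: TsOH·H2O (10 mol%), CH2Cl2/(CF3)2CHOH, 0 °C → rt
Reagents that add atoms: none
Why: Acid-assisted loss of benzyl alcohol from the electron-rich 2-hydroxybenzyl ether gives the ortho-quinone methide 22, which is captured at its exocyclic CH2 by the single nucleophilic ring CH of the enolized triketone 21 (Michael addition with rearomatization), the usual way of forging the methylene links of acylphloroglucinol oligomers; the silyl ether is kept on so that the ring is not activated further toward scission of the central link.

Step 10
Reactants: 23 protected tetramer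
Product: 24 tetramer bis(benzyl ether) (both silyl groups removed)
Conditions: Bu4NF, AcOH, THF, 0 °C → rt
Reagents that add atoms: none
Why: Fluoride cleaves the two aryl silyl ethers through Si–F bond formation with a phenoxide leaving group, and acetic acid buffers the medium so that the methylene links and enolized triketones are not exposed to basic fluoride.

Step 11
Reactants: 24 tetramer bis(benzyl ether)
Product: 25 target CNP0541376.0
Conditions: H2 (1 atm), Pd/C (10 wt% palladium on carbon), EtOAc/MeOH, rt
Reagents that add atoms: none
Why: Hydrogenolysis of the two aryl benzyl ethers over palladium on carbon should leave the hydrogen-bonded aryl ketones, the enolized triketone rings and the diarylmethane links untouched under these mild conditions and release the target with toluene as the only co-product.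

**Compound list**

1 | 3-ethoxycyclobut-2-en-1-one | CCOC1=CC(=O)C1 | starting material
2 | formaldehyde | C=O | starting material
3 | cyclobutane-1,3-dione | O=C1CC(=O)C1 | intermediate
4 | 2-methylenecyclobutane-1,3-dione | C=C1C(=O)CC1=O | intermediate
5 | 2,2'-methylenebis(3-hydroxycyclobut-2-en-1-one) | O=C1CC(O)=C1CC1=C(O)CC1=O | intermediate
6 | 2,2'-methylenebis[3-(benzyloxy)cyclobut-2-en-1-one] | O=C1CC(OCc2ccccc2)=C1CC1=C(OCc2ccccc2)CC1=O | intermediate
7 | benzyl propargyl ether | C#CCOCc1ccccc1 | starting material
8 | lithium 3-(benzyloxy)prop-1-yn-1-ide | [Li]C#CCOCc1ccccc1 | intermediate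
9 | lithium 3-(benzyloxy)prop-1-yn-1-olate | [Li]OC#CCOCc1ccccc1 | intermediate
10 | 3-benzyloxy-1-(triisopropylsiloxy)propyne | CC(C)[Si](OC#CCOCc1ccccc1)(C(C)C)C(C)C | intermediate
11 | bis(vinylketene), 2,4-bis[1-(benzyloxy)ethenyl]penta-1,4-diene-1,5-dione | C=C(OCc1ccccc1)C(=C=O)CC(=C=O)C(=C)OCc1ccccc1 | intermediate
12 | bis(4-vinylcyclobutenone), 4,4'-methylenebis{4-[1-(benzyloxy)ethenyl]-2-[(benzyloxy)methyl]-3-[(triisopropylsilyl)oxy]cyclobut-2-en-1-one}, mixture of diastereomers | O=C1C(COCc2ccccc2)=C(O[Si](C(C)C)(C(C)C)C(C)C)C1(C(=C)OCc3ccccc3)CC4(C(=C)OCc5ccccc5)C(=O)C(COCc6ccccc6)=C4O[Si](C(C)C)(C(C)C)C(C)C | intermediate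
13 | bis(dienylketene), ketene and alkoxyvinyl groups cis on each central C=C | O=C=C(COCc1ccccc1)/C(O[Si](C(C)C)(C(C)C)C(C)C)=C(\C(=C)OCc1ccccc1)CC(/C(=C)OCc1ccccc1)=C(O[Si](C(C)C)(C(C)C)C(C)C)/C(=C=O)COCc1ccccc1 | intermediate
14 | bis(cyclohexa-2,4-dienone), 4,4'-methylenebis{5-(benzyloxy)-2-[(benzyloxy)methyl]-3-[(triisopropylsilyl)oxy]cyclohexa-2,4-dien-1-one} | O=C1CC(OCc2ccccc2)=C(CC3=C(OCc4ccccc4)CC(=O)C(COCc4ccccc4)=C3O[Si](C(C)C)(C(C)C)C(C)C)C(O[Si](C(C)C)(C(C)C)C(C)C)=C1COCc1ccccc1 | intermediate
15 | 4,4'-methylenebis{5-(benzyloxy)-2-[(benzyloxy)methyl]-3-[(triisopropylsilyl)oxy]phenol} | C(c1c(OCc2ccccc2)cc(O)c(COCc2ccccc2)c1O[Si](C(C)C)(C(C)C)C(C)C)c1c(OCc2ccccc2)cc(O)c(COCc2ccccc2)c1O[Si](C(C)C)(C(C)C)C(C)C | intermediate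
16 | dipropanoate of 15 | C(c1c(OCc2ccccc2)cc(OC(=O)CC)c(COCc2ccccc2)c1O[Si](C(C)C)(C(C)C)C(C)C)c1c(OCc2ccccc2)cc(OC(=O)CC)c(COCc2ccccc2)c1O[Si](C(C)C)(C(C)C)C(C)C | intermediate
17 | dibromide of 16, Br between OBn and propanoyloxy on each ring | C(c1c(OCc2ccccc2)c(Br)c(OC(=O)CC)c(COCc2ccccc2)c1O[Si](C(C)C)(C(C)C)C(C)C)c1c(OCc2ccccc2)c(Br)c(OC(=O)CC)c(COCc2ccccc2)c1O[Si](C(C)C)(C(C)C)C(C)C | intermediate
18 | bis(aryllithium) from 17 | C(c1c(OCc2ccccc2)c([Li])c(OC(=O)CC)c(COCc2ccccc2)c1O[Si](C(C)C)(C(C)C)C(C)C)c1c(OCc2ccccc2)c([Li])c(OC(=O)CC)c(COCc2ccccc2)c1O[Si](C(C)C)(C(C)C)C(C)C | intermediate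
19 | 1,1'-(methylenebis{6-(benzyloxy)-3-[(benzyloxy)methyl]-2-hydroxy-4-[(triisopropylsilyl)oxy]-5,1-phenylene})di(propan-1-one) | C(c1c(OCc2ccccc2)c(C(=O)CC)c(O)c(COCc2ccccc2)c1O[Si](C(C)C)(C(C)C)C(C)C)c1c(OCc2ccccc2)c(C(=O)CC)c(O)c(COCc2ccccc2)c1O[Si](C(C)C)(C(C)C)C(C)C | intermediate
20 | flopropione, 1-(2,4,6-trihydroxyphenyl)propan-1-one | CCC(=O)c1c(O)cc(O)cc1O | starting material
21 | propionylfilicinic acid, 3,5-dihydroxy-6,6-dimethyl-2-propanoylcyclohexa-2,4-dien-1-one | CCC(=O)C1=C(O)C=C(O)C(C)(C)C1=O | intermediate
22 | bis(ortho-quinone methide) from 19 | C=C1C(=O)C(C(=O)CC)=C(OCc2ccccc2)C(CC2=C(O[Si](C(C)C)(C(C)C)C(C)C)C(=C)C(=O)C(C(=O)CC)=C2OCc2ccccc2)=C1O[Si](C(C)C)(C(C)C)C(C)C | intermediate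
23 | tetramer, rings B and C as benzyl ether and triisopropylsilyl ether | CCC(=O)C1=C(O)C(Cc2c(O[Si](C(C)C)(C(C)C)C(C)C)c(Cc3c(O[Si](C(C)C)(C(C)C)C(C)C)c(CC4=C(O)C(C)(C)C(=O)C(C(=O)CC)=C4O)c(O)c(C(=O)CC)c3OCc3ccccc3)c(OCc3ccccc3)c(C(=O)CC)c2O)=C(O)C(C)(C)C1=O | intermediate
24 | tetramer bis(benzyl ether) | CCC(=O)C1=C(O)C(Cc2c(O)c(Cc3c(O)c(CC4=C(O)C(C)(C)C(=O)C(C(=O)CC)=C4O)c(O)c(C(=O)CC)c3OCc3ccccc3)c(OCc3ccccc3)c(C(=O)CC)c2O)=C(O)C(C)(C)C1=O | intermediate
25 | CNP0541376.0 | CCC(=O)C1=C(O)C(Cc2c(O)c(Cc3c(O)c(CC4=C(O)C(C)(C)C(=O)C(C(=O)CC)=C4O)c(O)c(C(=O)CC)c3O)c(O)c(C(=O)CC)c2O)=C(O)C(C)(C)C1=O | target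

**Step count and risks**

Total step count: 11. Longest linear sequence: 9 steps (1, 2, 4, 5, 6, 7, 9, 10, 11); steps 3 and 8 are side branches.

Steps most likely to fail:

Step 4. The donor-stabilized 3-alkoxycyclobutenone may open too slowly, so that the siloxyalkyne decomposes first. The vinylketene may dimerize or acylate phenol already formed, only one of the two four-membered rings may annulate, and the product may lose benzyl alcohol on prolonged heating. The fallback gives up the pericyclic construction and takes rings B and C from a bought arene. It sets out from flopropione 20 and formaldehyde 2: condensation with 0.5 equivalent of formaldehyde in dilute aqueous KOH at 0 °C (classical methylene bridging of acylphloroglucinols, flopropione in excess to hold back oligomers) should give 3,3'-methylenebis(2,4,6-trihydroxypropiophenone) F1. F1, an excess of 21 and two further equivalents of formaldehyde in aqueous KOH at 0 °C should then form the two outer methylene links at the remaining ring CH of each central ring. This comes back to the route at the target 25, after separation from the statistical homo-coupled products, and steps 5 to 7 and 9 to 11 are then not needed.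

Step 9. The acid may cleave or scramble the diarylmethane links by retro-Friedel–Crafts ionization, the quinone methide may oligomerize faster than it is captured twice, and the adduct may cyclodehydrate onto the neighbouring triketone. The fallback moves the quinone methide release to basic conditions. It sets out from 19: p-toluenesulfinic acid (2.5 equiv, CH2Cl2, rt) should exchange the benzyloxy groups for sulfonyl groups by fast capture with the sulfur nucleophile, giving the isolable bis(p-tolylsulfonylmethyl) compound F2. Treatment of F2 with 21 (3 equiv) and Cs2CO3 in CH2Cl2/MeCN at 0 °C → rt should then release the quinone methide by phenoxide-driven 1,4-elimination of sulfinate, and the enolate of 21 adds to it. This comes back to the route at 23.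

Step 1. Ring cleavage of the strained free dione by water (retro-Claisen opening) or polymerization of the methylene dione may outrun the formation of the bridge. The fallback builds the bridge on a robust vinylogous amide and frees the dione function only afterwards. It sets out from 1: pyrrolidine in EtOH at rt (addition–elimination) should give 3-(pyrrolidin-1-yl)cyclobut-2-en-1-one F3. F3 with formaldehyde 2 (0.5 equiv) and catalytic AcOH in EtOH at 60 °C should give 2,2'-methylenebis[3-(pyrrolidin-1-yl)cyclobut-2-en-1-one] F4 by attack of the enaminone α-carbon and Michael addition of a second enaminone. Hydrolysis of F4 in 2 M aqueous HCl at 50 °C comes back to the route at 5.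

**Further compounds**

F1 | step 4 | 3,3'-methylenebis(2,4,6-trihydroxypropiophenone) | CCC(=O)c1c(O)cc(O)c(Cc2c(O)cc(O)c(C(=O)CC)c2O)c1O
F2 | step 9 | bis(p-tolylsulfonylmethyl) analogue of 19 (each CH2OBn replaced by CH2SO2C6H4Me) | C(c1c(OCc2ccccc2)c(C(=O)CC)c(O)c(CS(=O)(=O)c2ccc(C)cc2)c1O[Si](C(C)C)(C(C)C)C(C)C)c1c(OCc2ccccc2)c(C(=O)CC)c(O)c(CS(=O)(=O)c2ccc(C)cc2)c1O[Si](C(C)C)(C(C)C)C(C)C
F3 | step 1 | 3-(pyrrolidin-1-yl)cyclobut-2-en-1-one | O=C1CC(N2CCCC2)=C1
F4 | step 1 | 2,2'-methylenebis[3-(pyrrolidin-1-yl)cyclobut-2-en-1-one] | O=C1CC(N2CCCC2)=C1CC1=C(N2CCCC2)CC1=O
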